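**Retrosynthetic overview**

- Target 22 comes from the (2S)-flavanone 21 by MOM removal, and 21 from flavone 19 by enantioselective conjugate reduction of C2=C3, so the only stereocentre is set last.
- Ring B of 19 is disconnected at C1'–C2' and C5'–C6' into pyranopyranone 9 (ring D plus a 2-pyrone) and 2-ethynylchromone 17 (rings A and C), joined by a pyrone–alkyne cycloaddition with loss of CO2.
- The feature behind this: on ring B, O at C4', the ring D vinyl carbon at C5', prenyl at C3' and H at C2' are C4, C3, C5 and C6 of a 4-oxy-2-pyrone already fused to the dimethylpyran, and C1' and C6' are the two carbons of a terminal alkyne.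
- 9 comes from 4-hydroxy-5-prenyl-2-pyrone 6 and 3-methylbut-2-enal, and 6 from methyl acetoacetate by dianion prenylation and dianion formylation. 17 comes from the chromone-2-carboxylate 13 of phloroacetophenone and diethyl oxalate.
- Ring order: the pyrone and ring D in one branch, rings A and C in the other, ring B in the key step, then C2.

Key step: step 9

Assumption: (S)-DTBM-SEGPHOS is taken to deliver hydride to the C2 face that gives the (2S)-flavanone; if the sense of induction is the opposite, the (R)-ligand is used with no other change.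

**Route**

Step 1
Reactants: 1 methyl acetoacetate; 2 prenyl bromide
Product: 3 methyl 7-methyl-3-oxooct-6-enoate
Conditions: NaH, THF, 0 °C; n-BuLi, 0 °C; then 2, 0 °C → rt; 1 M HCl
Reagents that add atoms: none
Why: Alkylation of the acetoacetate dianion, whose more basic terminal carbanion should react selectively with the allylic bromide by SN2.

Step 2
Reactants: 3 methyl 7-methyl-3-oxooct-6-enoate; 4 methyl formate
Product: 6 4-hydroxy-5-(3-methylbut-2-enyl)-2H-pyran-2-one, via hydroxymethylene keto ester 5 (not isolated)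
Conditions: LiN(i-Pr)2 (3 equiv), THF, –78 → 0 °C; 4, –78 °C → rt; cold 1 M HCl; then DBU, toluene, 80 °C; 1 M HCl
Reagents that add atoms: none
Why: Claisen-type formylation of the β-keto ester dianion at the γ-carbon (the third equivalent of base absorbs the acidic tricarbonyl product), then DBU-promoted lactonisation of the enol oxygen of 5 onto the methyl ester, the usual closure of 3,5-dioxo esters to 4-hydroxy-2-pyrones.

Step 3
Reactants: 6 4-hydroxy-5-(3-methylbut-2-enyl)-2H-pyran-2-one; 7 3-methylbut-2-enal
Product: 9 2,2-dimethyl-8-(3-methylbut-2-enyl)-2H,5H-pyrano[4,3-b]pyran-5-one, via 1-oxatriene 8 (not isolated)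
Conditions: ethylenediammonium diacetate (20 mol %), CH2Cl2, 40 °C
Reagents that add atoms: none
Why: Knoevenagel condensation at pyrone C3 (C5 is blocked by the prenyl group) should give oxatriene 8, which closes by oxa-6π electrocyclisation onto the C4 oxygen, the established formal (3+3) annulation of 4-hydroxy-2-pyrones with enals.

Step 4
Reactants: 10 2,4,6-trihydroxyacetophenone; 11 diethyl oxalate
Product: 13 ethyl 5,7-dihydroxy-4-oxo-4H-chromene-2-carboxylate, via diketo ester 12 (not isolated)
Conditions: NaOEt (5 equiv), EtOH, reflux; then conc. HCl, EtOH, reflux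
Reagents that add atoms: none
Why: Claisen condensation of the methyl ketone with diethyl oxalate and acid-catalysed cyclodehydration is the classical chromone-2-carboxylate synthesis, run here on the free phenols because the acidic ring closure would not spare MOM ethers.

Step 5
Reactants: 13 ethyl 5,7-dihydroxy-4-oxo-4H-chromene-2-carboxylate
Product: 14 ethyl 5,7-bis(methoxymethoxy)-4-oxo-4H-chromene-2-carboxylate
Conditions: NaH (2.5 equiv), MOMCl (3 equiv), DMF, 0 °C → rt
Reagents that add atoms: chloromethyl methyl ether (MOMCl), COCCl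
Why: Williamson-type O-alkylation of both phenoxides, with NaH in DMF chosen because the hydrogen-bonded 5-OH is not alkylated under amine-base conditions.

Step 6
Reactants: 14 ethyl 5,7-bis(methoxymethoxy)-4-oxo-4H-chromene-2-carboxylate
Product: 15 2-(hydroxymethyl)-5,7-bis(methoxymethoxy)-4H-chromen-4-one
Conditions: NaBH4, MeOH–THF, 0 °C
Reagents that add atoms: none
Why: Chemoselective borohydride reduction of the activated 2-carboxylate next to the unreactive vinylogous-ester C4 carbonyl, a known entry to 2-(hydroxymethyl)chromones.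

Step 7
Reactants: 15 2-(hydroxymethyl)-5,7-bis(methoxymethoxy)-4H-chromen-4-one
Product: 16 5,7-bis(methoxymethoxy)-4-oxo-4H-chromene-2-carbaldehyde
Conditions: Dess–Martin periodinane, CH2Cl2, 0 °C → rt
Reagents that add atoms: none
Why: Dess–Martin oxidation of the allylic-type primary alcohol to the aldehyde under non-basic conditions that should leave the chromone and the MOM ethers untouched.

Step 8
Reactants: 16 5,7-bis(methoxymethoxy)-4-oxo-4H-chromene-2-carbaldehyde
Product: 17 2-ethynyl-5,7-bis(methoxymethoxy)-4H-chromen-4-one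
Conditions: dimethyl (1-diazo-2-oxopropyl)phosphonate, K2CO3, MeOH–THF, 0 °C
Reagents that add atoms: dimethyl (1-diazo-2-oxopropyl)phosphonate, COP(=O)(OC)C(=[N+]=[N-])C(C)=O
Why: Ohira–Bestmann (Seyferth–Gilbert) homologation, in which the diazophosphonate anion freed by methanolysis adds to the aldehyde, Horner–Wadsworth–Emmons-type elimination gives a diazoalkene, and loss of N2 with 1,2-hydrogen shift gives the terminal alkyne; low temperature and short contact time limit methoxide addition to the chromone.

Step 9
Reactants: 9 2,2-dimethyl-8-(3-methylbut-2-enyl)-2H,5H-pyrano[4,3-b]pyran-5-one; 17 2-ethynyl-5,7-bis(methoxymethoxy)-4H-chromen-4-one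
Product: 19 2-[2,2-dimethyl-8-(3-methylbut-2-enyl)-2H-chromen-6-yl]-5,7-bis(methoxymethoxy)-4H-chromen-4-one, via bridged bicyclic lactone 18 (not isolated)
Conditions: 9 (1.5 equiv), BHT (cat.), degassed o-dichlorobenzene, sealed tube, 170 °C
Reagents that add atoms: none
Why: The electron-rich pyrone diene of 9 (C4a=C8a–C8=C7, that is pyrone C3 to C6) should add in a concerted, asynchronous normal-demand Diels–Alder reaction to the terminal alkyne of 17, bonding C4a to the alkyne CH (C5'–C6') and C7 to the chromone-bearing carbon (C1'–C2') to give lactone 18, which loses CO2 in a retro-(4+2) step. The closest known reaction type is the thermal benzannulation of 4-alkoxy-2-pyrones with propiolates and ynones. Ring B is closed by this intermolecular (4+2) cycloaddition followed by cycloreversion, and the CO2 loss makes the aromatisation irreversible. No stereocentre is created in the product, because the two bridgehead centres of 18 vanish on aromatisation. The step needs regioselectivity, which should follow because the ring oxygen on C7 and the ether oxygen on C8a both make C4a the nucleophilic diene terminus, matched to the electrophilic terminal carbon of the vinylogous ynone, and because this pairing also keeps the chromone away from the fully substituted C4a. It also needs site selectivity for the pyrone diene over the 2H-pyran diene (C3=C4–C4a=C8a), which the gem-dimethyl group at C2 should provide by shielding both faces at C3.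

Step 10
Reactants: 19 2-[2,2-dimethyl-8-(3-methylbut-2-enyl)-2H-chromen-6-yl]-5,7-bis(methoxymethoxy)-4H-chromen-4-one
Product: 21 (2S)-2-[2,2-dimethyl-8-(3-methylbut-2-enyl)-2H-chromen-6-yl]-5,7-bis(methoxymethoxy)chroman-4-one, via silyl enol ether 20 (not isolated)
Conditions: Cu(OAc)2·H2O (5 mol %), (S)-DTBM-SEGPHOS (5.5 mol %), (EtO)2MeSiH (3 equiv), toluene, 0 °C → rt; then aq. NH4Cl, THF, 0 °C
Reagents that add atoms: none
Why: Copper hydride-catalysed asymmetric conjugate reduction of the chromone C2=C3 bond, in which the ligand pocket should direct hydride to one face of C2 to set (S); running without an alcohol keeps the product masked as silyl enol ether 20 until a cold neutral work-up, which guards against ketone reduction and ring-opening racemisation and leaves the unactivated prenyl and chromene alkenes without a proton source for net reduction.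

Step 11
Reactants: 21 (2S)-2-[2,2-dimethyl-8-(3-methylbut-2-enyl)-2H-chromen-6-yl]-5,7-bis(methoxymethoxy)chroman-4-one
Product: 22 (2S)-2-[2,2-dimethyl-8-(3-methylbut-2-enyl)-2H-chromen-6-yl]-5,7-dihydroxychroman-4-one
Conditions: 3 M aq. HCl, MeOH–THF, 40 °C
Reagents that add atoms: none
Why: Acid-catalysed acetal cleavage of both MOM ethers with methanol as formaldehyde acceptor; the prenyl group has no free ortho phenol to cyclise onto, and the mild temperature is chosen to avoid acid-mediated ring opening at C2.

**Compound list**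

1 | methyl acetoacetate | CC(=O)CC(=O)OC | starting material
2 | prenyl bromide (1-bromo-3-methylbut-2-ene) | CC(C)=CCBr | starting material
3 | methyl 7-methyl-3-oxooct-6-enoate | COC(=O)CC(=O)CCC=C(C)C | intermediate
4 | methyl formate | COC=O | starting material
5 | methyl (Z)-4-(hydroxymethylene)-7-methyl-3-oxooct-6-enoate (enol form of the γ-formyl keto ester) | COC(=O)CC(=O)/C(CC=C(C)C)=C\O | intermediate (not isolated)
6 | 4-hydroxy-5-(3-methylbut-2-enyl)-2H-pyran-2-one | O=C1C=C(O)C(CC=C(C)C)=CO1 | intermediate
7 | 3-methylbut-2-enal | CC(C)=CC=O | starting material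
8 | (E)-3-(3-methylbut-2-enylidene)-5-(3-methylbut-2-enyl)-2H-pyran-2,4(3H)-dione (1-oxatriene) | CC(C)=C/C=C1/C(=O)OC=C(CC=C(C)C)C1=O | intermediate (not isolated)
9 | 2,2-dimethyl-8-(3-methylbut-2-enyl)-2H,5H-pyrano[4,3-b]pyran-5-one | O=C1OC=C(CC=C(C)C)C2=C1C=CC(C)(C)O2 | intermediate
10 | 2,4,6-trihydroxyacetophenone | CC(=O)c1c(O)cc(O)cc1O | starting material
11 | diethyl oxalate | CCOC(=O)C(=O)OCC | starting material
12 | ethyl 2,4-dioxo-4-(2,4,6-trihydroxyphenyl)butanoate | CCOC(=O)C(=O)CC(=O)c1c(O)cc(O)cc1O | intermediate (not isolated)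
13 | ethyl 5,7-dihydroxy-4-oxo-4H-chromene-2-carboxylate | CCOC(=O)c1cc(=O)c2c(O)cc(O)cc2o1 | intermediate
14 | ethyl 5,7-bis(methoxymethoxy)-4-oxo-4H-chromene-2-carboxylate | CCOC(=O)c1cc(=O)c2c(OCOC)cc(OCOC)cc2o1 | intermediate
15 | 2-(hydroxymethyl)-5,7-bis(methoxymethoxy)-4H-chromen-4-one | OCc1cc(=O)c2c(OCOC)cc(OCOC)cc2o1 | intermediate
16 | 5,7-bis(methoxymethoxy)-4-oxo-4H-chromene-2-carbaldehyde | O=Cc1cc(=O)c2c(OCOC)cc(OCOC)cc2o1 | intermediate
17 | 2-ethynyl-5,7-bis(methoxymethoxy)-4H-chromen-4-one | C#Cc1cc(=O)c2c(OCOC)cc(OCOC)cc2o1 | intermediate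
18 | racemic 2-oxabicyclo[2.2.2]octa-5,7-dien-3-one cycloadduct of 9 and 17 (bridged lactone; configuration of the two bridgeheads fixed by the bicycle) | O=C1OC2C(CC=C(C)C)=C3OC(C)(C)C=CC13C=C2c4cc(=O)c5c(OCOC)cc(OCOC)cc5o4 | intermediate (not isolated)
19 | 2-[2,2-dimethyl-8-(3-methylbut-2-enyl)-2H-chromen-6-yl]-5,7-bis(methoxymethoxy)-4H-chromen-4-one | CC(C)=CCc1cc(-c2cc(=O)c3c(OCOC)cc(OCOC)cc3o2)cc2c1OC(C)(C)C=C2 | intermediate
20 | (2S)-4-[diethoxy(methyl)silyloxy]-2-[2,2-dimethyl-8-(3-methylbut-2-enyl)-2H-chromen-6-yl]-5,7-bis(methoxymethoxy)-2H-chromene | CC(C)=CCc1cc([C@@H]2C=C(O[Si](C)(OCC)OCC)c3c(OCOC)cc(OCOC)cc3O2)cc2c1OC(C)(C)C=C2 | intermediate (not isolated)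
21 | (2S)-2-[2,2-dimethyl-8-(3-methylbut-2-enyl)-2H-chromen-6-yl]-5,7-bis(methoxymethoxy)chroman-4-one | CC(C)=CCc1cc([C@@H]2CC(=O)c3c(OCOC)cc(OCOC)cc3O2)cc2c1OC(C)(C)C=C2 | intermediate
22 | (2S)-2-[2,2-dimethyl-8-(3-methylbut-2-enyl)-2H-chromen-6-yl]-5,7-dihydroxychroman-4-one | CC(C)=CCc1cc([C@@H]2CC(=O)c3c(O)cc(O)cc3O2)cc2c1OC(C)(C)C=C2 | target

**Step count**

Total: 11 steps. Longest linear sequence: 8 steps (10 → 13 → 14 → 15 → 16 → 17 → 19 → 21 → 22). The pyrone branch (1 → 3 → 6 → 9) has 3 steps.

**Steps most likely to fail**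

Step 9. The alkyne may add across the 2H-pyran diene of 9 with loss of acetone instead of across the pyrone diene. Alternatively, cycloaddition at the fully substituted terminus C4a may be slower than thermal ring opening and hydrogen-shift isomerisation of 9 or oligomerisation of 17. The fallback defers ring D; it sets out from 6 (and uses 17) and comes back at 19. Pyrone 6 would be silylated (i-Pr3SiOTf, Et3N, CH2Cl2, 0 °C) to 4-(triisopropylsilyloxy)-5-(3-methylbut-2-enyl)-2H-pyran-2-one F1, a monocyclic 4-silyloxy-2-pyrone with an unsubstituted C3 and no second diene. Its thermal cycloaddition–decarboxylation with 17 (toluene, 130–150 °C) should give 5,7-bis(methoxymethoxy)-2-[3-(3-methylbut-2-enyl)-4-(triisopropylsilyloxy)phenyl]-4H-chromen-4-one F2 with the same regiochemistry. Bu4NF buffered with AcOH in THF would free the 4'-phenol, 2-[4-hydroxy-3-(3-methylbut-2-enyl)phenyl]-5,7-bis(methoxymethoxy)-4H-chromen-4-one F3. O-alkylation with 3-chloro-3-methylbut-1-yne (DBU, cat. CuCl2, MeCN, 0 °C) would give the propargyl ether 5,7-bis(methoxymethoxy)-2-[3-(3-methylbut-2-enyl)-4-(2-methylbut-3-yn-2-yloxy)phenyl]-4H-chromen-4-one F4. Heating F4 (N,N-diethylaniline, 150 °C) should close ring D at the only free ortho position C5' by propargyl Claisen rearrangement, 1,5-hydrogen shift and oxa-6π closure, giving 19.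

Step 10. Conversion of the electron-rich 2-aryl vinylogous ester may be low, the ketone may be reduced further after premature desilylation, the chromene alkene may undergo hydrocupration, or the enolate may ring-open with loss of the C2 configuration. The fallback replaces asymmetric catalysis by racemic reduction and resolution; it sets out from 19 and comes back at 21. Conjugate reduction of 19 with LiBH(s-Bu)3 (THF, –78 °C, cold NH4Cl quench) should give the racemic flavanone rac-2-[2,2-dimethyl-8-(3-methylbut-2-enyl)-2H-chromen-6-yl]-5,7-bis(methoxymethoxy)chroman-4-one F5. Preparative HPLC on an amylose tris(3,5-dimethylphenylcarbamate) phase would separate 21 from the (2R)-enantiomer, (2R)-2-[2,2-dimethyl-8-(3-methylbut-2-enyl)-2H-chromen-6-yl]-5,7-bis(methoxymethoxy)chroman-4-one F6. F6 can be racemised with catalytic DBU through the ring-opened chalcone and returned to the separation.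

Step 8. Methoxide or the diazophosphonate anion may add in conjugate fashion to the electron-poor chromone of 16 or of product 17, consuming material before or after homologation. The fallback replaces the diazo homologation by a halogen-based sequence without alkoxide or organolithium; it sets out from 16 and comes back at 17. Dibromo-olefination of 16 (CBr4, PPh3, Et3N, CH2Cl2, 0 °C; Corey–Fuchs first stage) should give 2-(2,2-dibromovinyl)-5,7-bis(methoxymethoxy)-4H-chromen-4-one F7. Selective hydrogenolysis of the less hindered bromine (Bu3SnH, cat. Pd(PPh3)4, toluene, rt) would give (Z)-2-(2-bromovinyl)-5,7-bis(methoxymethoxy)-4H-chromen-4-one F8. Anti-elimination of HBr from F8 with Bu4NF in DMF at rt should then give 17.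

**Further compounds**

F1 | step 9 | 4-(triisopropylsilyloxy)-5-(3-methylbut-2-enyl)-2H-pyran-2-one | O=C1C=C(O[Si](C(C)C)(C(C)C)C(C)C)C(CC=C(C)C)=CO1
F2 | step 9 | 5,7-bis(methoxymethoxy)-2-[3-(3-methylbut-2-enyl)-4-(triisopropylsilyloxy)phenyl]-4H-chromen-4-one | CC(C)=CCc1cc(-c2cc(=O)c3c(OCOC)cc(OCOC)cc3o2)ccc1O[Si](C(C)C)(C(C)C)C(C)C
F3 | step 9 | 2-[4-hydroxy-3-(3-methylbut-2-enyl)phenyl]-5,7-bis(methoxymethoxy)-4H-chromen-4-one | CC(C)=CCc1cc(-c2cc(=O)c3c(OCOC)cc(OCOC)cc3o2)ccc1O
F4 | step 9 | 5,7-bis(methoxymethoxy)-2-[3-(3-methylbut-2-enyl)-4-(2-methylbut-3-yn-2-yloxy)phenyl]-4H-chromen-4-one | CC(C)=CCc1cc(-c2cc(=O)c3c(OCOC)cc(OCOC)cc3o2)ccc1OC(C)(C)C#C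
F5 | step 10 | rac-2-[2,2-dimethyl-8-(3-methylbut-2-enyl)-2H-chromen-6-yl]-5,7-bis(methoxymethoxy)chroman-4-one | CC(C)=CCc1cc(C2CC(=O)c3c(OCOC)cc(OCOC)cc3O2)cc2c1OC(C)(C)C=C2
F6 | step 10 | (2R)-2-[2,2-dimethyl-8-(3-methylbut-2-enyl)-2H-chromen-6-yl]-5,7-bis(methoxymethoxy)chroman-4-one | CC(C)=CCc1cc([C@H]2CC(=O)c3c(OCOC)cc(OCOC)cc3O2)cc2c1OC(C)(C)C=C2
F7 | step 8 | 2-(2,2-dibromovinyl)-5,7-bis(methoxymethoxy)-4H-chromen-4-one | BrC(Br)=Cc1cc(=O)c2c(OCOC)cc(OCOC)cc2o1
F8 | step 8 | (Z)-2-(2-bromovinyl)-5,7-bis(methoxymethoxy)-4H-chromen-4-one | Br/C=C\c1cc(=O)c2c(OCOC)cc(OCOC)cc2o1
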